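The octane chain is numbered from the aryl-bearing carbon. The target is then a syn-1,3-diol diacetate in which the carbinol carbons C3 and C5 flank the C4 methylene. This O–C–C–C–O triad is treated as a latent 1,3-bis(boronic ester). The key step joins C4 to C3 by lithiation–borylation: the primary boronate of (R)-1,2-bis(pinacolboryl)pentane (C4 and C5, from asymmetric diboration of 1-pentene) captures the sparteine-configured α-lithiated triisopropylbenzoate of O-benzyl dihydroconiferyl alcohol. A 1,2-metalate rearrangement forges C3–C4 and sets C3 under reagent control, and oxidation of both C–B bonds in the same flask gives the syn-diol. Acetylation and hydrogenolysis finish the route.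

Key step: step 4

Assumption: the (R,R)-configured TADDOL-derived phosphonite is taken to deliver the (R)-bis(boronate) 5 in step 3; if the sense of induction is the opposite, its (S,S)-enantiomer is used instead.

Step 1
Reactants: 1 4-(3-hydroxypropyl)-2-methoxyphenol (dihydroconiferyl alcohol)
Product: 2 3-[4-(benzyloxy)-3-methoxyphenyl]propan-1-ol
Conditions: BnBr, K2CO3, acetone, reflux
Reagents that add atoms: benzyl bromide, BrCc1ccccc1
Why: Williamson etherification; K2CO3 deprotonates only the phenol (far more acidic than the primary alcohol), so benzylation should occur at the phenolic oxygen alone.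

Step 2
Reactants: 2 3-[4-(benzyloxy)-3-methoxyphenyl]propan-1-ol
Product: 3 3-[4-(benzyloxy)-3-methoxyphenyl]propyl 2,4,6-triisopropylbenzoate
Conditions: 2,4,6-triisopropylbenzoic acid, PPh3, DIAD, THF, 0 °C to rt
Reagents that add atoms: 2,4,6-triisopropylbenzoic acid, CC(C)c1cc(C(C)C)c(C(=O)O)c(C(C)C)c1
Why: Mitsunobu esterification activates the unhindered primary alcohol as an alkoxyphosphonium ion that the hindered carboxylate displaces, which avoids a sluggish acylation with a shielded acyl donor; no stereocentre is involved.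

Step 3
Reactants: 4 1-pentene
Product: 5 (R)-1,2-bis(4,4,5,5-tetramethyl-1,3,2-dioxaborolan-2-yl)pentane
Conditions: B2pin2, Pt(dba)3 (1 mol%), (R,R)-TADDOL-derived phenylphosphonite bearing 3,5-diethylphenyl groups (1.2 mol%), THF, 60 °C, sealed tube
Reagents that add atoms: bis(pinacolato)diboron, CC1(C)OB(OC1(C)C)B1OC(C)(C)C(C)(C)O1
Why: Platinum-catalysed enantioselective alkene diboration: oxidative addition of the B–B bond to zerovalent platinum, alkene insertion into a Pt–B bond and reductive elimination give syn addition of two boryl groups, with the chiral phosphonite selecting the alkene face and thereby setting the C–B stereocentre that becomes C5.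

Step 4
Reactants: 3 3-[4-(benzyloxy)-3-methoxyphenyl]propyl 2,4,6-triisopropylbenzoate; 5 (R)-1,2-bis(4,4,5,5-tetramethyl-1,3,2-dioxaborolan-2-yl)pentane
Product: 9 (3R,5S)-1-[4-(benzyloxy)-3-methoxyphenyl]octane-3,5-diol, via lithiated benzoate 6 (not isolated), via boronate complex 7 (not isolated), via 1,3-bis(boronic ester) 8 (not isolated)
Conditions: 3, s-BuLi, (−)-sparteine, Et2O, −78 °C; then 5, −78 °C to reflux; then THF, aq. NaOH, H2O2, 0 °C to rt
Reagents that add atoms: hydrogen peroxide, OO
Why: s-BuLi/(−)-sparteine removes the pro-S α-proton of benzoate 3 (carbonyl-directed deprotonation) to give the configurationally stable carbenoid 6, which adds with retention to the less hindered primary boron of 5 to form ate complex 7; on warming, the C4 methylene migrates from boron to carbon anti-periplanar to the departing triisopropylbenzoate (inversion) and so forms the C3–C4 bond of 8. The closest known reaction type is the lithiation–borylation (Matteson-type 1,2-metalate) homologation of 1,2-bis(boronic esters) with sparteine-derived lithiated benzoates, followed by stereoretentive peroxide oxidation of both C–B bonds. No ring is closed. C3 is set by the reagent alone through the retention–inversion–retention sequence, which should give 3R with (−)-sparteine, while C5 is carried unchanged from 5 because its C–B bond is only oxidised with retention, so the syn-(3R,5S)-diol should result. The step needs site selectivity for the primary over the secondary boronate, secured by the steric difference and a near-equimolar amount of carbenoid at −78 °C, where 7 does not yet release a new boronic ester; it also needs α-lithiation of the benzoate in preference to the benzylic ether and the arene, secured by pre-complexation of s-BuLi to the benzoate carbonyl in Et2O at −78 °C.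

Step 5
Reactants: 9 (3R,5S)-1-[4-(benzyloxy)-3-methoxyphenyl]octane-3,5-diol
Product: 10 (3R,5S)-1-[4-(benzyloxy)-3-methoxyphenyl]octane-3,5-diyl diacetate
Conditions: Ac2O, pyridine, DMAP (cat.), CH2Cl2, rt
Reagents that add atoms: acetic anhydride, CC(=O)OC(C)=O
Why: DMAP-catalysed acylation of both secondary alcohols; only O–H bonds react, so the two stereocentres are untouched.

Step 6
Reactants: 10 (3R,5S)-1-[4-(benzyloxy)-3-methoxyphenyl]octane-3,5-diyl diacetate
Product: 11 (3R,5S)-1-(4-hydroxy-3-methoxyphenyl)octane-3,5-diyl diacetate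
Conditions: H2 (1 atm), 10% Pd/C, EtOAc, rt
Reagents that add atoms: none
Why: Hydrogenolysis of the benzyl aryl ether over palladium on carbon under neutral conditions should free the phenol and leave the aliphatic acetates and both stereocentres unchanged.

Compound list
1 | 4-(3-hydroxypropyl)-2-methoxyphenol (dihydroconiferyl alcohol) | OCCCc1ccc(O)c(OC)c1 | starting material
2 | 3-[4-(benzyloxy)-3-methoxyphenyl]propan-1-ol | OCCCc1ccc(OCc2ccccc2)c(OC)c1 | intermediate
3 | 3-[4-(benzyloxy)-3-methoxyphenyl]propyl 2,4,6-triisopropylbenzoate | CC(C)c1cc(C(C)C)c(C(=O)OCCCc2ccc(OCc3ccccc3)c(OC)c2)c(C(C)C)c1 | intermediate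
4 | 1-pentene | C=CCCC | starting material
5 | (R)-1,2-bis(4,4,5,5-tetramethyl-1,3,2-dioxaborolan-2-yl)pentane | CCC[C@@H](CB1OC(C)(C)C(C)(C)O1)B1OC(C)(C)C(C)(C)O1 | intermediate
6 | lithiated benzoate: (S)-1-lithio-3-[4-(benzyloxy)-3-methoxyphenyl]propyl 2,4,6-triisopropylbenzoate, present as its (−)-sparteine complex | CC(C)c1cc(C(C)C)c(C(=O)O[C@@H]([Li])CCc2ccc(OCc3ccccc3)c(OC)c2)c(C(C)C)c1 | intermediate
7 | boronate complex: lithium borate formed by addition of 6 to the primary boron of 5 | [Li+].CCC[C@@H](C[B-]1(OC(C)(C)C(C)(C)O1)[C@@H](CCc1ccc(OCc2ccccc2)c(OC)c1)OC(=O)c1c(C(C)C)cc(C(C)C)cc1C(C)C)B1OC(C)(C)C(C)(C)O1 | intermediate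
8 | 1,3-bis(boronic ester): 2,2'-{(3R,5S)-1-[4-(benzyloxy)-3-methoxyphenyl]octane-3,5-diyl}bis(4,4,5,5-tetramethyl-1,3,2-dioxaborolane) | CCC[C@@H](C[C@@H](CCc1ccc(OCc2ccccc2)c(OC)c1)B1OC(C)(C)C(C)(C)O1)B1OC(C)(C)C(C)(C)O1 | intermediate
9 | (3R,5S)-1-[4-(benzyloxy)-3-methoxyphenyl]octane-3,5-diol | CCC[C@@H](C[C@@H](CCc1ccc(OCc2ccccc2)c(OC)c1)O)O | intermediate
10 | (3R,5S)-1-[4-(benzyloxy)-3-methoxyphenyl]octane-3,5-diyl diacetate | CCC[C@@H](C[C@@H](CCc1ccc(OCc2ccccc2)c(OC)c1)OC(C)=O)OC(C)=O | intermediate
11 | (3R,5S)-1-(4-hydroxy-3-methoxyphenyl)octane-3,5-diyl diacetate | CCC[C@@H](C[C@@H](CCc1ccc(O)c(OC)c1)OC(C)=O)OC(C)=O | target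

Total step count: 6.
Longest linear sequence: 5 steps (steps 1, 2, 4, 5, 6); step 3 is a one-step side branch.

Steps most likely to fail

Step 4. The carbenoid may be lost through competing lithiation at the benzylic ether CH2 or on the electron-rich arene. It may also attack the secondary boronate or homologate twice, and the 1,2-migration may be incomplete. The fallback sets out from 2 and comes back at 9. Alcohol 2 is oxidised (Dess–Martin periodinane, CH2Cl2) to 3-[4-(benzyloxy)-3-methoxyphenyl]propanal F1. F1 is converted with propane-1,3-dithiol and BF3·OEt2 into 2-{2-[4-(benzyloxy)-3-methoxyphenyl]ethyl}-1,3-dithiane F2. Deprotonation with n-BuLi (THF, −30 °C) gives the 2-lithio-1,3-dithiane F3. F3 opens commercial (S)-2-propyloxirane at its CH2 terminus to give (S)-1-(2-{2-[4-(benzyloxy)-3-methoxyphenyl]ethyl}-1,3-dithian-2-yl)pentan-2-ol F4. This makes the same C3–C4 bond by umpolung alkylation, with C5 taken from the epoxide. Dithiane removal (MeI, CaCO3, aqueous MeCN) gives (S)-1-[4-(benzyloxy)-3-methoxyphenyl]-5-hydroxyoctan-3-one F5. Chelation-controlled syn reduction (Et2BOMe, NaBH4, THF/MeOH, −78 °C; Narasaka–Prasad reduction) should then deliver 9.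

Step 3. Facial selectivity in the insertion may be insufficient for a small unbranched alkene, and the volatile alkene may be lost at 60 °C. Any minor enantiomer of 5 would be carried in step 4 into the anti-diol, which should be separable from 9 by chromatography. The fallback sets out from 4 and comes back at 5. Cross-metathesis of 4 with vinylboronic acid pinacol ester (second-generation Grubbs catalyst, CH2Cl2, 40 °C) should give (E)-2-(pent-1-en-1-yl)-4,4,5,5-tetramethyl-1,3,2-dioxaborolane F6. Enantioselective copper-catalysed protoboration of F6 (B2pin2, MeOH, CuCl, NaOt-Bu, a chiral imidazolinium-derived carbene ligand of the enantiomeric series that gives the R product, THF, −15 °C) then gives 5. Here the stereocentre is set by Cu–B addition across the alkenylboronate followed by protonation, not by diboration.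

Step 2. Esterification with the hindered acid may stall, or the ester may be hard to free from the hydrazine dicarboxylate and phosphine oxide. The fallback sets out from 2 and comes back at 8, which is oxidised in the same flask to 9 as in step 4. Alcohol 2 is carbamoylated (N,N-diisopropylcarbamoyl chloride, Et3N, toluene, reflux) to 3-[4-(benzyloxy)-3-methoxyphenyl]propyl N,N-diisopropylcarbamate F7. s-BuLi/(−)-sparteine (Et2O, −78 °C) gives the (S)-configured lithiated carbamate F8. F8 adds to the primary boron of 5 to give the carbamate boronate complex F9. MgBr2·OEt2 and warming to reflux trigger the 1,2-migration with loss of the carbamate to give 8, and NaOH/H2O2 then gives 9.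

Further compounds
F1 | step 4 | 3-[4-(benzyloxy)-3-methoxyphenyl]propanal | O=CCCc1ccc(OCc2ccccc2)c(OC)c1
F2 | step 4 | 2-{2-[4-(benzyloxy)-3-methoxyphenyl]ethyl}-1,3-dithiane | C1CSC(CCc2ccc(OCc3ccccc3)c(OC)c2)SC1
F3 | step 4 | 2-lithio-2-{2-[4-(benzyloxy)-3-methoxyphenyl]ethyl}-1,3-dithiane | [Li]C1(CCc2ccc(OCc3ccccc3)c(OC)c2)SCCCS1
F4 | step 4 | (S)-1-(2-{2-[4-(benzyloxy)-3-methoxyphenyl]ethyl}-1,3-dithian-2-yl)pentan-2-ol | CCC[C@H](O)CC1(CCc2ccc(OCc3ccccc3)c(OC)c2)SCCCS1
F5 | step 4 | (S)-1-[4-(benzyloxy)-3-methoxyphenyl]-5-hydroxyoctan-3-one | CCC[C@H](O)CC(=O)CCc1ccc(OCc2ccccc2)c(OC)c1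
F6 | step 3 | (E)-2-(pent-1-en-1-yl)-4,4,5,5-tetramethyl-1,3,2-dioxaborolane | CCC/C=C/B1OC(C)(C)C(C)(C)O1
F7 | step 2 | 3-[4-(benzyloxy)-3-methoxyphenyl]propyl N,N-diisopropylcarbamate | CC(C)N(C(C)C)C(=O)OCCCc1ccc(OCc2ccccc2)c(OC)c1
F8 | step 2 | (S)-1-lithio-3-[4-(benzyloxy)-3-methoxyphenyl]propyl N,N-diisopropylcarbamate | CC(C)N(C(C)C)C(=O)O[C@@H]([Li])CCc1ccc(OCc2ccccc2)c(OC)c1
F9 | step 2 | carbamate boronate complex: lithium borate from F8 and the primary boron of 5 | [Li+].CCC[C@@H](C[B-]1(OC(C)(C)C(C)(C)O1)[C@@H](CCc1ccc(OCc2ccccc2)c(OC)c1)OC(=O)N(C(C)C)C(C)C)B1OC(C)(C)C(C)(C)O1
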